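Numbering (daucane): C1 = ring-fusion C(CH3), C2/C3 = CH2CH2, C4 = C(OH)iPr, C5 = ring-fusion CH, C6 = CH–O-vanilloyl, C7 = CH2, C8 = C(=C14H2), C9 = CHOH, C10 = CH2. α is the face of H5, β the face of the C1 methyl group.
Late disconnections: the C6–O acyl bond (vanillate), C8=C14 (Mannich methylenation of a C9 ketone), C9–OH (1,2-reduction, then inversion) and C4–iPr (organometallic addition to a C4 ketone). These lead back to a trans-hydroazulenone with a C4 ketone, a C6 silyl ether and a C9 ketal.
Enabling feature: in the seven-membered ring, C9–O stands 1,5 to the C4–O of the five-membered ring along C9–C10–C1–C5–C4, and C5–C6–C7–C8–C9 is a five-carbon arc. Reconnecting C5 to C9 gives a donor–acceptor cyclobutane (C5–C1–C10–C9), the retron of an intramolecular de Mayo reaction.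
Key disconnection: C5–C1 and C9–C10, back to a 2-methoxycyclopentene (C5–C9) that carries a 4-methylpent-4-enoyl chain (C4, C3, C2, C1(=C10), CH3) on C5. Its one stereocentre, C6–OTBS, comes from a CBS reduction; C6 relays to C1 and C5 in the key step, and these relay to C4 and C9.
Ring order: cyclopentene C5–C9 (bought), then cyclopentanone C1–C5 plus cyclobutane (photocycloaddition), then C5–C9 cleavage, which turns the five-membered ring into the seven-membered ring (two-atom expansion by C1 and C10). The arene is bought.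

Key step: step 6

Assumption: hydride addition to the exocyclic C8(=CH2)–C9 enone is taken to occur from the α-face (anti to the axial C1 methyl group), so the 9α-alcohol is reached by reduction followed by inversion.

Step 1
Reactants: 1 3-methoxycyclopent-2-en-1-one
Product: 2 2-bromo-3-methoxycyclopent-2-en-1-one
Conditions: NBS (1.05 equiv), CH2Cl2, 0 °C → rt, dark
Reagents that add atoms: N-bromosuccinimide O=C1CCC(=O)N1Br
Why: Electrophilic α-bromination of a vinylogous ester, in which the enol-ether-activated C2 (future C5) is the only nucleophilic carbon, installs the handle for the later metalation.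

Step 2
Reactants: 2 2-bromo-3-methoxycyclopent-2-en-1-one
Product: 3 (1S)-2-bromo-3-methoxycyclopent-2-en-1-ol
Conditions: (R)-Me-CBS (0.2 equiv), BH3·SMe2 (0.7 equiv), THF, −20 °C; MeOH quench, NaHCO3 work-up
Reagents that add atoms: none
Why: In this Corey–Bakshi–Shibata reduction of an α-bromo cyclic enone the bromoalkenyl flank acts as the large group, so the (R)-catalyst should deliver hydride to give the (S)-carbinol, which is the future C6 and the only stereocentre made by catalysis.

Step 3
Reactants: 3 (1S)-2-bromo-3-methoxycyclopent-2-en-1-ol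
Product: 4 [(1S)-2-bromo-3-methoxycyclopent-2-en-1-yl]oxy(tert-butyl)dimethylsilane
Conditions: TBSCl, imidazole, DMF, rt
Reagents that add atoms: tert-butyldimethylsilyl chloride CC(C)(C)[Si](C)(C)Cl
Why: Standard silylation under basic conditions converts the acid-labile allylic alcohol into a bulky silyl ether that later shields one face of the ring, without touching the stereocentre.

Step 4
Reactants: 5 4-methylpent-4-enoic acid
Product: 6 N-methoxy-N,4-dimethylpent-4-enamide
Conditions: MeNH(OMe)·HCl, EDC·HCl, Et3N, CH2Cl2, 0 °C → rt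
Reagents that add atoms: N,O-dimethylhydroxylamine hydrochloride CNOC.Cl
Why: Carbodiimide amidation gives the Weinreb amide, whose chelated tetrahedral adduct stops the coming acylation at the ketone stage.

Step 5
Reactants: 4 [(1S)-2-bromo-3-methoxycyclopent-2-en-1-yl]oxy(tert-butyl)dimethylsilane; 6 N-methoxy-N,4-dimethylpent-4-enamide
Product: 7 1-[(5S)-5-(tert-butyldimethylsilyloxy)-2-methoxycyclopent-1-en-1-yl]-4-methylpent-4-en-1-one
Conditions: 4, n-BuLi (1.05 equiv), THF, −78 °C; then 6, −78 → −20 °C; pH 7 buffer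
Reagents that add atoms: none
Why: Bromine–lithium exchange gives a ring-locked β-methoxyvinyllithium that cannot β-eliminate, and the Weinreb ketone synthesis joins it to the six-carbon side chain while C6 stays untouched.

Step 6
Reactants: 7 1-[(5S)-5-(tert-butyldimethylsilyloxy)-2-methoxycyclopent-1-en-1-yl]-4-methylpent-4-en-1-one
Product: 9 (3aS,4S,8aR)-4-(tert-butyldimethylsilyloxy)-7,7-dimethoxy-8a-methyloctahydroazulen-3(2H)-one, via cyclobutane photoadduct 8 (not isolated)
Conditions: hν (300 nm), MeCN–acetone 9:1, degassed, 0.01 M, 0 °C; then solvent switch to MeOH, CSA (0.1 equiv), 0 °C → rt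
Reagents that add atoms: methanol CO
Why: The acetone-sensitised triplet of the vinylogous ester C4(=O)–C5=C9(OMe) closes C5–C1 in a 5-exo mode (rule of five, three-atom tether C4–C3–C2) and the 1,4-biradical then collapses by C9–C10 bonding to the four-membered ring (straight, not crossed), which is an intramolecular enone–alkene [2+2] photocycloaddition. In acidic methanol the donor–acceptor cyclobutane opens by retro-aldol-type heterolysis of C5–C9 (push from the C9 methoxy group, pull from the protonated C4 ketone, release of ring strain), so the cyclopentane C5–C6–C7–C8–C9 takes up C1 and C10 and becomes the cycloheptane, while methanol traps the C9 oxocarbenium ion as the dimethyl ketal that keeps C9 apart from C4. The closest known reaction type is the intramolecular de Mayo reaction of O-protected enols of 2-(pent-4-enoyl)cyclopentanones, which gives bicyclo[5.3.0]decanediones. C1 is controlled by C6: the silyloxy group next to C5 shields one face of the cyclopentene, both new bonds form anti to it, and this places the C1 methyl group trans to the C6 oxygen on the seven-membered ring, as in the target. C5 is set when the C4 enol ketonises, because axial protonation anti to the axial C1 methyl group and acid-mediated equilibration should both favour the trans-fused ketone (C4 and OTBS diequatorial), whereas the cis isomer needs an axial C4 or a syn-axial OTBS/C2 pair. The step needs regioselectivity (secured by the tether length and by a ring-locked enone that cannot lose energy by E/Z isomerisation), facial selectivity (OTBS) and chemoselective masking (only the ionised C9 is ketalised, the hindered C4 ketone is not).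

Step 7
Reactants: 9 (3aS,4S,8aR)-4-(tert-butyldimethylsilyloxy)-7,7-dimethoxy-8a-methyloctahydroazulen-3(2H)-one
Product: 10 (3R,3aS,4S,8aR)-4-(tert-butyldimethylsilyloxy)-7,7-dimethoxy-8a-methyl-3-(propan-2-yl)decahydroazulen-3-ol
Conditions: iPrMgCl (2 equiv), LaCl3·2LiCl (1 equiv), THF, 0 °C; then water
Reagents that add atoms: isopropylmagnesium chloride CC(C)[Mg]Cl
Why: The lanthanide-mediated Grignard 1,2-addition suppresses enolisation and β-hydride reduction, and the nucleophile should attack C4 from the α-face next to H5 because the β-face carries the C5–C6 bond and the C1 methyl group, which gives the 4β-hydroxy-4α-isopropyl carbinol.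

Step 8
Reactants: 10 (3R,3aS,4S,8aR)-4-(tert-butyldimethylsilyloxy)-7,7-dimethoxy-8a-methyl-3-(propan-2-yl)decahydroazulen-3-ol
Product: 11 (3R,3aS,4S,8aR)-7,7-dimethoxy-8a-methyl-3-(propan-2-yl)decahydroazulene-3,4-diol
Conditions: TBAF (1.5 equiv), THF, rt → 40 °C
Reagents that add atoms: none
Why: Fluoride desilylation frees only the C6 hydroxyl group, since the ketal and the tertiary alcohol are inert to the basic medium.

Step 9
Reactants: 12 vanillic acid (4-hydroxy-3-methoxybenzoic acid)
Product: 14 4-(tert-butyldimethylsilyloxy)-3-methoxybenzoic acid, via bis-silylated vanillate 13 (not isolated)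
Conditions: TBSCl (2.3 equiv), imidazole, DMF, rt; then AcOH–THF–H2O 3:1:1, rt
Reagents that add atoms: tert-butyldimethylsilyl chloride CC(C)(C)[Si](C)(C)Cl
Why: Bis-silylation followed by selective hydrolysis of the labile silyl ester masks the phenol, so that it cannot compete in the acylation and Mitsunobu steps.

Step 10
Reactants: 11 (3R,3aS,4S,8aR)-7,7-dimethoxy-8a-methyl-3-(propan-2-yl)decahydroazulene-3,4-diol; 14 4-(tert-butyldimethylsilyloxy)-3-methoxybenzoic acid
Product: 15 (3R,3aS,4S,8aR)-3-hydroxy-7,7-dimethoxy-8a-methyl-3-(propan-2-yl)decahydroazulen-4-yl 4-(tert-butyldimethylsilyloxy)-3-methoxybenzoate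
Conditions: DCC, DMAP, CH2Cl2, rt
Reagents that add atoms: none
Why: The Steglich esterification acylates the secondary C6 hydroxyl group in preference to the tertiary C4 hydroxyl group and, as an O-acylation, retains the configuration at C6.

Step 11
Reactants: 15 (3R,3aS,4S,8aR)-3-hydroxy-7,7-dimethoxy-8a-methyl-3-(propan-2-yl)decahydroazulen-4-yl 4-(tert-butyldimethylsilyloxy)-3-methoxybenzoate
Product: 16 (3R,3aS,4S,8aR)-3-hydroxy-8a-methyl-7-oxo-3-(propan-2-yl)decahydroazulen-4-yl 4-(tert-butyldimethylsilyloxy)-3-methoxybenzoate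
Conditions: PPTS (0.2 equiv), acetone–H2O 10:1, 40 °C
Reagents that add atoms: water O
Why: Mild acid-catalysed ketal hydrolysis unmasks the C9 ketone, now the only enolisable carbonyl group, and leaves the ester, the aryl silyl ether and the tertiary alcohol intact.

Step 12
Reactants: 16 (3R,3aS,4S,8aR)-3-hydroxy-8a-methyl-7-oxo-3-(propan-2-yl)decahydroazulen-4-yl 4-(tert-butyldimethylsilyloxy)-3-methoxybenzoate
Product: 19 (3R,3aS,4S,8aR)-3-hydroxy-8a-methyl-6-methylidene-7-oxo-3-(propan-2-yl)decahydroazulen-4-yl 4-(tert-butyldimethylsilyloxy)-3-methoxybenzoate, via Mannich base 17 (not isolated), via trimethylammonium iodide 18 (not isolated)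
Conditions: LiHMDS (2.2 equiv), THF, −78 °C; CH2=NMe2+ I−, −78 → 0 °C; aqueous work-up; MeI, CH2Cl2, rt; sat. aq NaHCO3, rt
Reagents that add atoms: N,N-dimethylmethyleneiminium iodide (Eschenmoser's salt) C=[N+](C)C.[I-]; iodomethane CI (its methyl group stays only in intermediate 18)
Why: Kinetic deprotonation should occur at C8 rather than at the neopentyl C10, and the Mannich reaction followed by quaternisation and E1cB (Hofmann-type) elimination turns the new aminomethyl group into the C8=C14 methylene of an α-methylene ketone.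

Step 13
Reactants: 19 (3R,3aS,4S,8aR)-3-hydroxy-8a-methyl-6-methylidene-7-oxo-3-(propan-2-yl)decahydroazulen-4-yl 4-(tert-butyldimethylsilyloxy)-3-methoxybenzoate
Product: 20 (3R,3aS,4S,7R,8aR)-3,7-dihydroxy-8a-methyl-6-methylidene-3-(propan-2-yl)decahydroazulen-4-yl 4-(tert-butyldimethylsilyloxy)-3-methoxybenzoate
Conditions: NaBH4, CeCl3·7H2O, MeOH, −78 °C
Reagents that add atoms: none
Why: In the Luche 1,2-reduction hydride should come from the α-face, because the axial C1 methyl group is syn-axial to the β-trajectory at C9, and this gives the 9β (axial) allylic alcohol.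

Step 14
Reactants: 20 (3R,3aS,4S,7R,8aR)-3,7-dihydroxy-8a-methyl-6-methylidene-3-(propan-2-yl)decahydroazulen-4-yl 4-(tert-butyldimethylsilyloxy)-3-methoxybenzoate
Product: 21 (3R,3aS,4S,7S,8aR)-7-(chloroacetoxy)-3-hydroxy-8a-methyl-6-methylidene-3-(propan-2-yl)decahydroazulen-4-yl 4-(tert-butyldimethylsilyloxy)-3-methoxybenzoate
Conditions: ClCH2CO2H, PPh3, DIAD, toluene, 0 °C → rt
Reagents that add atoms: chloroacetic acid OC(=O)CCl
Why: The Mitsunobu reaction with the strongly acidic chloroacetic acid displaces the activated axial 9β-oxygen by SN2 attack from the open α-face and so sets the 9α (S) configuration by inversion, while the tertiary C4 hydroxyl group does not react.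

Step 15
Reactants: 21 (3R,3aS,4S,7S,8aR)-7-(chloroacetoxy)-3-hydroxy-8a-methyl-6-methylidene-3-(propan-2-yl)decahydroazulen-4-yl 4-(tert-butyldimethylsilyloxy)-3-methoxybenzoate
Product: 22 (3R,3aS,4S,7S,8aR)-3,7-dihydroxy-8a-methyl-6-methylidene-3-(propan-2-yl)decahydroazulen-4-yl 4-hydroxy-3-methoxybenzoate (target)
Conditions: K2CO3 (0.5 equiv), MeOH, 0 °C → rt; aq NH4Cl
Reagents that add atoms: none
Why: Base-catalysed methanolysis removes the activated chloroacetate and the electron-poor aryl silyl ether, while the hindered C6 vanillate, further deactivated as its phenoxide, should survive and no stereocentre is touched.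

Compound list
1 | 3-methoxycyclopent-2-en-1-one | COC1=CC(=O)CC1 | starting material
2 | 2-bromo-3-methoxycyclopent-2-en-1-one | COC1=C(Br)C(=O)CC1 | intermediate
3 | (1S)-2-bromo-3-methoxycyclopent-2-en-1-ol | COC1=C(Br)[C@@H](O)CC1 | intermediate
4 | [(1S)-2-bromo-3-methoxycyclopent-2-en-1-yl]oxy(tert-butyl)dimethylsilane | COC1=C(Br)[C@@H](O[Si](C)(C)C(C)(C)C)CC1 | intermediate
5 | 4-methylpent-4-enoic acid | C=C(C)CCC(=O)O | starting material
6 | N-methoxy-N,4-dimethylpent-4-enamide | C=C(C)CCC(=O)N(C)OC | intermediate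
7 | 1-[(5S)-5-(tert-butyldimethylsilyloxy)-2-methoxycyclopent-1-en-1-yl]-4-methylpent-4-en-1-one | C=C(C)CCC(=O)C1=C(OC)CC[C@@H]1O[Si](C)(C)C(C)(C)C | intermediate
8 | cyclobutane photoadduct (angular 5-4-5 tricycle; cyclobutane C5–C1–C10–C9, C4 ketone, C9 methoxy, C6 OTBS anti to the two new bonds) | C[C@]12CCC(=O)[C@]13[C@@H](O[Si](C)(C)C(C)(C)C)CC[C@]3(OC)C2 | intermediate
9 | (3aS,4S,8aR)-4-(tert-butyldimethylsilyloxy)-7,7-dimethoxy-8a-methyloctahydroazulen-3(2H)-one (trans-fused) | C1C[C@H](O[Si](C)(C)C(C)(C)C)[C@@H]2[C@](C)(CCC2=O)CC1(OC)OC | intermediate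
10 | (3R,3aS,4S,8aR)-4-(tert-butyldimethylsilyloxy)-7,7-dimethoxy-8a-methyl-3-(propan-2-yl)decahydroazulen-3-ol | C1C[C@H](O[Si](C)(C)C(C)(C)C)[C@@H]2[C@](C)(CC[C@@]2(O)C(C)C)CC1(OC)OC | intermediate
11 | (3R,3aS,4S,8aR)-7,7-dimethoxy-8a-methyl-3-(propan-2-yl)decahydroazulene-3,4-diol | C1C[C@H](O)[C@@H]2[C@](C)(CC[C@@]2(O)C(C)C)CC1(OC)OC | intermediate
12 | vanillic acid | COc1cc(ccc1O)C(=O)O | starting material
13 | tert-butyldimethylsilyl 4-(tert-butyldimethylsilyloxy)-3-methoxybenzoate | COc1cc(ccc1O[Si](C)(C)C(C)(C)C)C(=O)O[Si](C)(C)C(C)(C)C | intermediate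
14 | 4-(tert-butyldimethylsilyloxy)-3-methoxybenzoic acid | COc1cc(ccc1O[Si](C)(C)C(C)(C)C)C(=O)O | intermediate
15 | (3R,3aS,4S,8aR)-3-hydroxy-7,7-dimethoxy-8a-methyl-3-(propan-2-yl)decahydroazulen-4-yl 4-(tert-butyldimethylsilyloxy)-3-methoxybenzoate | C1C[C@H](OC(=O)c3ccc(O[Si](C)(C)C(C)(C)C)c(OC)c3)[C@@H]2[C@](C)(CC[C@@]2(O)C(C)C)CC1(OC)OC | intermediate
16 | (3R,3aS,4S,8aR)-3-hydroxy-8a-methyl-7-oxo-3-(propan-2-yl)decahydroazulen-4-yl 4-(tert-butyldimethylsilyloxy)-3-methoxybenzoate | C1C[C@H](OC(=O)c3ccc(O[Si](C)(C)C(C)(C)C)c(OC)c3)[C@@H]2[C@](C)(CC[C@@]2(O)C(C)C)CC1=O | intermediate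
17 | Mannich base (C8 dimethylaminomethyl ketone, C8 epimers) | CN(C)CC1C[C@H](OC(=O)c3ccc(O[Si](C)(C)C(C)(C)C)c(OC)c3)[C@@H]2[C@](C)(CC[C@@]2(O)C(C)C)CC1=O | intermediate
18 | trimethylammonium iodide of 17 | C[N+](C)(C)CC1C[C@H](OC(=O)c3ccc(O[Si](C)(C)C(C)(C)C)c(OC)c3)[C@@H]2[C@](C)(CC[C@@]2(O)C(C)C)CC1=O.[I-] | intermediate
19 | (3R,3aS,4S,8aR)-3-hydroxy-8a-methyl-6-methylidene-7-oxo-3-(propan-2-yl)decahydroazulen-4-yl 4-(tert-butyldimethylsilyloxy)-3-methoxybenzoate | C=C1C[C@H](OC(=O)c3ccc(O[Si](C)(C)C(C)(C)C)c(OC)c3)[C@@H]2[C@](C)(CC[C@@]2(O)C(C)C)CC1=O | intermediate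
20 | (3R,3aS,4S,7R,8aR)-3,7-dihydroxy-8a-methyl-6-methylidene-3-(propan-2-yl)decahydroazulen-4-yl 4-(tert-butyldimethylsilyloxy)-3-methoxybenzoate (9β-alcohol) | C=C1C[C@H](OC(=O)c3ccc(O[Si](C)(C)C(C)(C)C)c(OC)c3)[C@@H]2[C@](C)(CC[C@@]2(O)C(C)C)C[C@H]1O | intermediate
21 | (3R,3aS,4S,7S,8aR)-7-(chloroacetoxy)-3-hydroxy-8a-methyl-6-methylidene-3-(propan-2-yl)decahydroazulen-4-yl 4-(tert-butyldimethylsilyloxy)-3-methoxybenzoate | C=C1C[C@H](OC(=O)c3ccc(O[Si](C)(C)C(C)(C)C)c(OC)c3)[C@@H]2[C@](C)(CC[C@@]2(O)C(C)C)C[C@@H]1OC(=O)CCl | intermediate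
22 | (3R,3aS,4S,7S,8aR)-3,7-dihydroxy-8a-methyl-6-methylidene-3-(propan-2-yl)decahydroazulen-4-yl 4-hydroxy-3-methoxybenzoate | C=C1C[C@H](OC(=O)c2ccc(O)c(OC)c2)[C@@H]2[C@](C)(CC[C@@]2(O)C(C)C)C[C@@H]1O | target

Total step count: 15. Longest linear sequence: 13 steps (steps 1–3, 5–8 and 10–15).

Steps most likely to fail

Step 6. The 1,4-biradical may revert instead of closing, and the side chain may partly reach the silyloxy-bearing face. In protic acid the opening of the cyclobutane may be slower than loss of the silyl ether, or C5 may not reach the trans-fused arrangement. The fallback separates the two events and changes the trigger. It sets out from 8, which is then isolated and purified after the irradiation, and this also removes any facial isomer. The ring expansion is run under aprotic conditions with TMSI (CH2Cl2, −78 °C): the C4 ketone is silylated, the C5–C9 bond breaks heterolytically, and iodide demethylates the C9 oxocarbenium ion by SN2 attack. After aqueous work-up this should give (3aS,4S,8aR)-4-(tert-butyldimethylsilyloxy)-8a-methyloctahydroazulene-3,7-dione F1. Chemoselective ketalisation of the unhindered C9 ketone (HC(OMe)3, MeOH, PPTS, rt) comes back to the route at 9.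

Step 7. Deprotonation at C5 followed by β-elimination of the silanolate, hydride transfer from the branched Grignard reagent, or plain lack of reactivity at the hindered carbonyl group may outrun the addition. The fallback uses a smaller sp2 nucleophile without β-hydrogen and completes the isopropyl group afterwards. It sets out from 9, which is treated with 2-propenyllithium/CeCl3 (THF, −78 °C). Attack from the same α-face should give (3S,3aS,4S,8aR)-4-(tert-butyldimethylsilyloxy)-7,7-dimethoxy-8a-methyl-3-(prop-1-en-2-yl)decahydroazulen-3-ol F2. Its only C=C bond is then hydrogenated (H2, Pd/C, EtOAc), and the route is rejoined at 10.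

Step 14. The carboxylate may attack the exocyclic CH2 terminus (SN2′ transposition), the allylic oxyphosphonium ion may ionise with loss of stereochemical integrity, or elimination to a diene may take over. The fallback avoids any displacement at C9 and relies on reagent control instead of reduction plus inversion. It sets out from 19, which is reduced with (R)-Me-CBS and catecholborane (toluene, −78 °C). With the methylidene-bearing flank as the large group, this should give directly (3R,3aS,4S,7S,8aR)-3,7-dihydroxy-8a-methyl-6-methylidene-3-(propan-2-yl)decahydroazulen-4-yl 4-(tert-butyldimethylsilyloxy)-3-methoxybenzoate F3. Methanolysis of the aryl silyl ether (K2CO3, MeOH) comes back to the route at 22.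

Further compounds
F1 | step 6 | (3aS,4S,8aR)-4-(tert-butyldimethylsilyloxy)-8a-methyloctahydroazulene-3,7-dione | C1C[C@H](O[Si](C)(C)C(C)(C)C)[C@@H]2[C@](C)(CCC2=O)CC1=O
F2 | step 7 | (3S,3aS,4S,8aR)-4-(tert-butyldimethylsilyloxy)-7,7-dimethoxy-8a-methyl-3-(prop-1-en-2-yl)decahydroazulen-3-ol | C1C[C@H](O[Si](C)(C)C(C)(C)C)[C@@H]2[C@](C)(CC[C@@]2(O)C(C)=C)CC1(OC)OC
F3 | step 14 | (3R,3aS,4S,7S,8aR)-3,7-dihydroxy-8a-methyl-6-methylidene-3-(propan-2-yl)decahydroazulen-4-yl 4-(tert-butyldimethylsilyloxy)-3-methoxybenzoate | C=C1C[C@H](OC(=O)c3ccc(O[Si](C)(C)C(C)(C)C)c(OC)c3)[C@@H]2[C@](C)(CC[C@@]2(O)C(C)C)C[C@@H]1O
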